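**Plan** (1,2-dihydronaphthalene numbering: ring A = benzo ring C4a–C8a, ring B = C1–C4 plus C4a/C8a; C1 carries the syringyl ring, C2 and C3 the methyls)
- Cuts, in order: C2–C3 and C4–C4a together (ring B), then the C1–ring A bond (alkenyl–aryl coupling), the propanoyl–aryl bond and the two O–Si bonds; both aryl rings trace back to 4-bromo-2,6-dimethoxyphenol.
- Enabling feature: in ring B the sp2 atoms C3 and C4 hold their ring bonds (to sp3 C2 and to aromatic C4a) on the same side of C3=C4, which is the arrangement of Br and B in syn-bromoborated propyne. C2 is a secondary carbon next to the diarylmethine C1, so a C2–metal bond can be set by syn-hydroboration of a C1=C2 alkene.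
- Forward: the pendant ring (Br/Li exchange) and ring A (lithiation next to Br, Br kept) are joined as a (Z)-1,1-diarylpropene; asymmetric hydroboration; boron–zinc exchange and a one-pot Negishi/Suzuki–Miyaura double coupling with bromoborated propyne close ring B last; desilylation.
- Stereochemistry: cis C1/C2 from syn addition of H (to C1) and B (to C2) across the (Z)-alkene and retention at C2 in the exchange and the coupling; absolute configuration from the isopinocampheylborane reagent.

Key step: step 7

Remark (assumption): the sense of induction of IpcBH2 on the (Z)-diarylpropene is taken from its behaviour with other trisubstituted aryl alkenes (reagent from (+)-α-pinene gives the 2S boron-bearing centre); if the opposite sense is found, the reagent from (−)-α-pinene is used.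
Abbreviations in names: ArBr = 6-bromo-2,4-dimethoxy-3-(triisopropylsilyloxy)phenyl (becomes ring A); ArSi = 3,5-dimethoxy-4-(triisopropylsilyloxy)phenyl (pendant ring).

Step 1
Reactants: 1 4-bromo-2,6-dimethoxyphenol
Product: 2 (4-bromo-2,6-dimethoxyphenoxy)triisopropylsilane
Conditions: iPr3SiCl, imidazole, DMF, 40 °C
Reagents that add atoms: chlorotriisopropylsilane, CC(C)[Si](Cl)(C(C)C)C(C)C
Why: O-silylation of the hindered phenol should give an aryl silyl ether that withstands organolithium, organozinc and borane reagents and falls to fluoride at the end.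

Step 2
Reactants: 2 (4-bromo-2,6-dimethoxyphenoxy)triisopropylsilane; 3 N-methoxy-N-methylpropanamide
Product: 5 1-(ArSi)propan-1-one, via aryllithium 4 (not isolated)
Conditions: n-BuLi, THF, −78 °C; then 3, −78 to 0 °C; aq. NH4Cl
Reagents that add atoms: none
Why: Bromine–lithium exchange followed by acylation with an N-methoxy-N-methylamide should stop at the ketone, because the chelated tetrahedral adduct survives until work-up.

Step 3
Reactants: 5 1-(ArSi)propan-1-one
Product: 7 (Z)-1-(ArSi)prop-1-en-1-yl trifluoromethanesulfonate, via sodium enolate 6 (not isolated)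
Conditions: NaN(SiMe3)2, THF, −78 °C; then PhNTf2, −78 to 0 °C
Reagents that add atoms: N-phenylbis(trifluoromethanesulfonimide), O=S(=O)(N(c1ccccc1)S(=O)(=O)C(F)(F)F)C(F)(F)F
Why: Kinetic deprotonation of an aryl ethyl ketone should give the (Z)-enolate (oxygen cis to methyl), and O-triflation fixes that geometry in the enol triflate.

Step 4
Reactants: 2 (4-bromo-2,6-dimethoxyphenoxy)triisopropylsilane; 7 (Z)-1-(ArSi)prop-1-en-1-yl trifluoromethanesulfonate
Product: 10 (Z)-1-(ArBr)-1-(ArSi)prop-1-ene, via aryllithium 8 (not isolated), via arylzinc chloride 9 (not isolated)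
Conditions: 2, lithium 2,2,6,6-tetramethylpiperidide, THF, −78 °C; ZnCl2, −78 °C to rt; then 7, Pd(PPh3)4 (5 mol %), THF, 55 °C
Reagents that add atoms: none
Why: The only ring protons of 2 lie between bromine and methoxy and are removed by the amide base, and the derived arylzinc should undergo Negishi coupling with the alkenyl triflate with retention of geometry (ring A ends cis to methyl), since zerovalent palladium inserts into the alkenyl triflate far faster than into the hindered, electron-rich aryl bromide.

Step 5
Reactants: 11 propyne; 12 pinacol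
Product: 14 2-[(Z)-2-bromoprop-1-enyl]-4,4,5,5-tetramethyl-1,3,2-dioxaborolane, via alkenyldibromoborane 13 (not isolated)
Conditions: BBr3, CH2Cl2, −78 °C to rt; then 12, 0 °C
Reagents that add atoms: boron tribromide, BrB(Br)Br
Why: Haloboration of the terminal alkyne is syn, with boron on the terminal and bromine on the internal carbon, and pinacol replaces the B–Br bonds to give a stable (Z)-bromoalkenylboronate that carries the CH=C(CH3) unit of ring B.

Step 6
Reactants: 10 (Z)-1-(ArBr)-1-(ArSi)prop-1-ene
Product: 16 diethyl[(1S,2S)-1-(ArBr)-1-(ArSi)propan-2-yl]borane, via isopinocampheylborane adduct 15 (not isolated)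
Conditions: IpcBH2 (from (+)-α-pinene), Et2O, −35 to 0 °C; then Et2BH, 50 °C; volatiles removed, crude 16 kept under argon
Reagents that add atoms: diethylborane, CCBCC
Why: Asymmetric hydroboration of a trisubstituted aryl alkene places boron on the less substituted C2 and hydrogen on C1 from the same face, so the (Z)-geometry fixes the C1/C2 relative configuration while the isopinocampheyl group selects the face (2S and therefore 1S), and ligand exchange with Et2BH gives the diethylborane needed for boron–zinc exchange.

Step 7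
Reactants: 16 diethyl[(1S,2S)-1-(ArBr)-1-(ArSi)propan-2-yl]borane; 14 2-[(Z)-2-bromoprop-1-enyl]-4,4,5,5-tetramethyl-1,3,2-dioxaborolane
Product: 19 (1S,2S)-1-(ArSi)-6,8-dimethoxy-2,3-dimethyl-7-(triisopropylsilyloxy)-1,2-dihydronaphthalene, via secondary alkylzinc 17 (not isolated), via alkenylboronate 18 (not isolated)
Conditions: iPr2Zn (3 equiv), neat, 25 °C, volatiles removed; then 14 (2.2 equiv), Pd(OAc)2 (4 mol %), CPhos (8 mol %), THF, 25 °C; then aq. K3PO4, 60 °C (one pot)
Reagents that add atoms: none
Why: Boron–zinc exchange turns the secondary C–B bond of 16 into a configurationally stable C–Zn bond with retention (17); zerovalent palladium then inserts into the C–Br bond of 14, the secondary alkyl group passes from zinc to palladium with retention and reductive elimination forms C2–C3 (18). On addition of aqueous base the same catalyst inserts into the aryl C4a–Br bond, the base-activated alkenylboronate transmetalates within the molecule and reductive elimination from a seven-membered palladacycle forms C4–C4a. The closest known reaction types are the palladium-catalysed coupling of hydroboration-derived secondary alkylzinc reagents with alkenyl halides and the one-pot Negishi/Suzuki–Miyaura use of (Z)-2-bromoprop-1-enylboronates; ring B closes in the second coupling as a six-membered ring-closing cross-coupling, possible because the (Z)-geometry of 14 puts C2 and boron on the same side of the double bond. No stereocenter is created: C1 is untouched and C2 keeps the configuration from step 6 because each transfer (B to Zn, Zn to Pd, reductive elimination) goes with retention. The step needs chemoselectivity (alkenyl C–Br before the hindered aryl C–Br, C–Zn before C–B) and no β-hydride elimination at C2, which the order of addition, the inertness of the boronate without base and the bulky biarylphosphine should secure.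

Step 8
Reactants: 19 (1S,2S)-1-(ArSi)-6,8-dimethoxy-2,3-dimethyl-7-(triisopropylsilyloxy)-1,2-dihydronaphthalene
Product: 20 4-[(1S,2S)-7-hydroxy-6,8-dimethoxy-2,3-dimethyl-1,2-dihydronaphthalen-1-yl]-2,6-dimethoxyphenol
Conditions: Bu4NF, AcOH, THF, 0 °C
Reagents that add atoms: none
Why: Buffered fluoride should cleave both aryl silyl ethers without touching the styrenyl double bond or the two stereocenters.

**Compound list**
1 | 4-bromo-2,6-dimethoxyphenol | COc1cc(Br)cc(OC)c1O | starting material
2 | (4-bromo-2,6-dimethoxyphenoxy)triisopropylsilane | COc1cc(Br)cc(OC)c1O[Si](C(C)C)(C(C)C)C(C)C | intermediate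
3 | N-methoxy-N-methylpropanamide | CCC(=O)N(C)OC | starting material
4 | [3,5-dimethoxy-4-(triisopropylsilyloxy)phenyl]lithium | [Li]c1cc(OC)c(O[Si](C(C)C)(C(C)C)C(C)C)c(OC)c1 | intermediate
5 | 1-[3,5-dimethoxy-4-(triisopropylsilyloxy)phenyl]propan-1-one | CCC(=O)c1cc(OC)c(O[Si](C(C)C)(C(C)C)C(C)C)c(OC)c1 | intermediate
6 | sodium (Z)-1-[3,5-dimethoxy-4-(triisopropylsilyloxy)phenyl]prop-1-en-1-olate | [Na+].C/C=C(\[O-])c1cc(OC)c(O[Si](C(C)C)(C(C)C)C(C)C)c(OC)c1 | intermediate
7 | (Z)-1-[3,5-dimethoxy-4-(triisopropylsilyloxy)phenyl]prop-1-en-1-yl trifluoromethanesulfonate | C/C=C(\OS(=O)(=O)C(F)(F)F)c1cc(OC)c(O[Si](C(C)C)(C(C)C)C(C)C)c(OC)c1 | intermediate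
8 | [6-bromo-2,4-dimethoxy-3-(triisopropylsilyloxy)phenyl]lithium | [Li]c1c(Br)cc(OC)c(O[Si](C(C)C)(C(C)C)C(C)C)c1OC | intermediate
9 | [6-bromo-2,4-dimethoxy-3-(triisopropylsilyloxy)phenyl]zinc chloride | Cl[Zn]c1c(Br)cc(OC)c(O[Si](C(C)C)(C(C)C)C(C)C)c1OC | intermediate
10 | (Z)-1-[6-bromo-2,4-dimethoxy-3-(triisopropylsilyloxy)phenyl]-1-[3,5-dimethoxy-4-(triisopropylsilyloxy)phenyl]prop-1-ene (methyl cis to the bromoaryl ring) | C/C=C(/c1cc(OC)c(O[Si](C(C)C)(C(C)C)C(C)C)c(OC)c1)c1c(Br)cc(OC)c(O[Si](C(C)C)(C(C)C)C(C)C)c1OC | intermediate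
11 | propyne | CC#C | starting material
12 | pinacol (2,3-dimethylbutane-2,3-diol) | CC(C)(O)C(C)(C)O | starting material
13 | dibromo[(Z)-2-bromoprop-1-enyl]borane | C/C(Br)=C/B(Br)Br | intermediate
14 | 2-[(Z)-2-bromoprop-1-enyl]-4,4,5,5-tetramethyl-1,3,2-dioxaborolane | C/C(Br)=C/B1OC(C)(C)C(C)(C)O1 | intermediate
15 | [(1S,2S)-1-(ArBr)-1-(ArSi)propan-2-yl](isopinocampheyl)borane, isopinocampheyl group from (+)-α-pinene | C[C@H]1[C@H](B[C@@H](C)[C@@H](c3cc(OC)c(O[Si](C(C)C)(C(C)C)C(C)C)c(OC)c3)c3c(Br)cc(OC)c(O[Si](C(C)C)(C(C)C)C(C)C)c3OC)C[C@@H]2C[C@H]1C2(C)C | intermediate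
16 | diethyl[(1S,2S)-1-(ArBr)-1-(ArSi)propan-2-yl]borane | CCB(CC)[C@@H](C)[C@@H](c1cc(OC)c(O[Si](C(C)C)(C(C)C)C(C)C)c(OC)c1)c1c(Br)cc(OC)c(O[Si](C(C)C)(C(C)C)C(C)C)c1OC | intermediate
17 | isopropyl[(1S,2S)-1-(ArBr)-1-(ArSi)propan-2-yl]zinc | CC(C)[Zn][C@@H](C)[C@@H](c1cc(OC)c(O[Si](C(C)C)(C(C)C)C(C)C)c(OC)c1)c1c(Br)cc(OC)c(O[Si](C(C)C)(C(C)C)C(C)C)c1OC | intermediate
18 | 2-[(1Z,3S,4S)-4-(ArBr)-4-(ArSi)-2,3-dimethylbut-1-enyl]-4,4,5,5-tetramethyl-1,3,2-dioxaborolane | C/C([C@@H](C)[C@@H](c1cc(OC)c(O[Si](C(C)C)(C(C)C)C(C)C)c(OC)c1)c1c(Br)cc(OC)c(O[Si](C(C)C)(C(C)C)C(C)C)c1OC)=C/B1OC(C)(C)C(C)(C)O1 | intermediate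
19 | (1S,2S)-1-[3,5-dimethoxy-4-(triisopropylsilyloxy)phenyl]-6,8-dimethoxy-2,3-dimethyl-7-(triisopropylsilyloxy)-1,2-dihydronaphthalene (cis) | COc1cc([C@H]2c3c(cc(OC)c(O[Si](C(C)C)(C(C)C)C(C)C)c3OC)C=C(C)[C@H]2C)cc(OC)c1O[Si](C(C)C)(C(C)C)C(C)C | intermediate
20 | 4-[(1S,2S)-7-hydroxy-6,8-dimethoxy-2,3-dimethyl-1,2-dihydronaphthalen-1-yl]-2,6-dimethoxyphenol (CNP0141907.1) | COc1cc([C@H]2c3c(cc(OC)c(O)c3OC)C=C(C)[C@H]2C)cc(OC)c1O | target

**Count and risks**
Total steps: 8. Longest linear sequence: 7 (steps 1, 2, 3, 4, 6, 7, 8; step 5 is a side branch).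

Steps most likely to fail:

Step 7. Configuration at C2 may be lost through β-hydride elimination and re-addition on palladium or through slow inversion of the open-chain secondary alkylzinc. The isopropyl group on zinc may be transferred in competition, and palladium may insert into the aryl bromide too early. The fallback sets out from 10 and uses tin-hydride radical chemistry with propyne 11 itself: Bu3SnH (slow addition), AIBN, excess 11, tert-butanol/PhCF3, 80 °C, sealed vessel. The aryl radical at C4a should add to the terminal carbon of propyne, the vinyl radical should close on C2 of the diarylalkene, and the doubly benzylic C1 radical should take hydrogen from the face away from the C2 methyl. This should give the cis compound as a racemate, that is 19 together with its mirror image ent-19 F1. Chromatography on a chiral stationary phase brings the route back to 19.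

Step 6. The bulky borane may add slowly to the hindered trisubstituted alkene, with poor facial selectivity or with partial delivery of boron to C1. The fallback sets out from 10 and uses copper-catalysed enantioselective protoboration (CuCl, a chiral bisphosphine, NaOtBu, B2pin2, MeOH, THF). Syn addition of boron to C2 and copper to C1, then protonation of the benzylic C–Cu bond with retention, should give the pinacol boronate F2 with the same relative configuration. Two equivalents of EtMgBr then exchange the pinacol for ethyl groups and the route is rejoined at 16.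

Step 4. Transmetalation of the di-ortho-substituted arylzinc may be slow, palladium may insert into the aryl bromide and give oligomers, and the alkene geometry may erode. The fallback sets out from 2 and 5: aryllithium 8, made as in step 4, is added to ketone 5 in the presence of CeCl3 to give the tertiary alcohol F3. Acid-catalysed dehydration (p-TsOH, toluene, 60 °C) gives 10 together with its geometric isomer, the (E)-alkene F4. The two are separated on AgNO3-impregnated silica, the unwanted isomer is recycled by iodine-catalysed equilibration, and the route is rejoined at 10.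

**Further compounds**
F1 | step 7 | ent-19, (1R,2R)-1-[3,5-dimethoxy-4-(triisopropylsilyloxy)phenyl]-6,8-dimethoxy-2,3-dimethyl-7-(triisopropylsilyloxy)-1,2-dihydronaphthalene | COc1cc([C@@H]2c3c(cc(OC)c(O[Si](C(C)C)(C(C)C)C(C)C)c3OC)C=C(C)[C@@H]2C)cc(OC)c1O[Si](C(C)C)(C(C)C)C(C)C
F2 | step 6 | 2-[(1S,2S)-1-(ArBr)-1-(ArSi)propan-2-yl]-4,4,5,5-tetramethyl-1,3,2-dioxaborolane | CC1(C)OB(OC1(C)C)[C@@H](C)[C@@H](c1cc(OC)c(O[Si](C(C)C)(C(C)C)C(C)C)c(OC)c1)c1c(Br)cc(OC)c(O[Si](C(C)C)(C(C)C)C(C)C)c1OC
F3 | step 4 | 1-(ArBr)-1-(ArSi)propan-1-ol (racemic) | CCC(O)(c1cc(OC)c(O[Si](C(C)C)(C(C)C)C(C)C)c(OC)c1)c1c(Br)cc(OC)c(O[Si](C(C)C)(C(C)C)C(C)C)c1OC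
F4 | step 4 | (E)-1-(ArBr)-1-(ArSi)prop-1-ene (methyl trans to the bromoaryl ring) | C/C=C(\c1cc(OC)c(O[Si](C(C)C)(C(C)C)C(C)C)c(OC)c1)c1c(Br)cc(OC)c(O[Si](C(C)C)(C(C)C)C(C)C)c1OC
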